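## Structural features

- Target 17 is a flavone: benzene ring A is fused to the 4-pyranone ring C, and the 2,4,5-trihydroxyphenyl ring B is attached through the C2–C1' bond.
- Every carbon of the chromone core is substituted: a chelated 5-OH, prenyl at C6, OMe at C7, prenyl at C8 and a third prenyl at C3.
- There is no stereocentre and no alkene geometry to set, because each side chain ends in CH=CMe2. The problem is one of constitution and functional-group compatibility.
- The three trisubstituted alkenes are the fragile carbon groups. Protonation gives a tertiary cation that the 5-OH (from the C6 chain), the 2'-OH or the C4 carbonyl oxygen (from the C3 chain) can trap as a cyclic ether.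
- Ring B is a hydroxyquinol, which air oxidises to a hydroxyquinone as soon as it is deprotonated. The single methyl ether at O7 must also be told apart from four phenols.
- The real difficulty is that the usual ways of making ring C (ester-to-diketone acyl shift, acid cyclodehydration) and of putting carbon on C6 and C8 (sigmatropic shifts near 195 °C) are conditions a prenyl group next to a phenol does not tolerate.
- The key step uses the fact that the chains on C3 (ring C), C6 and C8 (ring A) are identical and differ from allyl only at the terminal carbon. The three C2''=C3'' bonds can therefore be written last, from three CH=CH2 groups that are inert to acid, base and heat.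

## Logic of the disconnections

**17 ⇒ 16.** The three aryl O–acetyl bonds on ring B are cut. Acetates can be removed by catalytic carbonate in methanol, so no acid meets the prenyl groups. The demand on the forward step is strict exclusion of air while the ring B phenoxides exist.

**16 ⇒ 14 + 15.** The three CH=CMe2 double bonds are cut back to CH=CH2, with 15 as the donor of the isopropylidene unit. This removes all three acid-labile alkenes at once and leaves a substrate whose side chains survive everything needed to build the core. The forward step must exchange all three termini, favour cross- over self-metathesis and avoid double-bond migration. The ring B acetates and the chelated 5-OH of 14 are kept as they are: neither binds the ruthenium carbene and neither needs acid for removal.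

**14 ⇒ 12 (through 13).** The acetates are traced back to allyl ethers. Ring B needs a protecting group that is stable to strong base and to acid while ring C is made, yet comes off under neutral conditions without touching C-allyl groups or the 7-OMe. O-Allyl meets this, because zerovalent palladium ionises an allyl–O bond but not an allyl–C bond. Triol 13 is not isolated but acetylated in the same flask, which limits its exposure to air.

**12 ⇒ 11.** The O1–C2 bond is cut (cyclodehydration of a 1,3-diketone). Keeping O2' of ring B allylated at this stage is a deliberate improvement: only ring A then offers a free hydroxyl, so the closure cannot go the wrong way round onto the ring A carbonyl. The forward step needs an acid mild enough to leave ortho-allyl phenols and aryl allyl ethers alone.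

**11 ⇒ 10.** The C2–C3 bond (enolate carbon to aroyl carbon) is cut by the reverse of an intramolecular O-to-C acyl shift. This turns a difficult intermolecular C–C bond formation between two hindered partners into an ester formation. The forward step needs a non-nucleophilic base, since the enolate carbon is secondary.

**10 ⇒ 5 + 8 (through 9).** The ester C–O bond is cut, dividing the molecule into a ring A ketone and a ring B acid of similar size. The forward step must acylate only one of the two equivalent, hydrogen-bonded hydroxyls of 5.

**8 ⇒ 6 + 2 (through 7).** Four O–allyl bonds are cut. One reagent caps the three phenols and the acid, and the ester is then saponified in the same flask. The forward step must be run without air.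

**5 ⇒ 4.** The two aryl–allyl bonds at the future C6 and C8 are cut by a reverse double aromatic Claisen rearrangement. The symmetry of 4 makes the outcome unambiguous, and the 7-OMe sits between the two migrating groups from the start, so no selective methylation is needed.

**4 ⇒ 3 + 2.** The bond between the ketone α-carbon and the third allyl group (future C3–C1'') is cut. Placing this alkylation here, on a ketone with no free phenol and only one kind of acidic hydrogen, avoids a later alkylation of a diketone next to unprotected phenols. The forward step must stop at monoalkylation.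

**3 ⇒ 1 + 2.** Two O–allyl bonds are cut, leading to the catalogue acetophenone 1 and to 2, the source of all carbon side chains up to the key step.

## Other disconnections considered

**Alternative 1:** Ring A is cut at C8–C8a and C5–C6.
- *Forward key step:* the enol ether A2, made from the symmetric ketone A1, is C-acylated twice by A3, first at its vinylic carbon and then at the other α-carbon. Enolisation aromatises the ring to A4, with the methoxy carbon and both prenyl groups in place.
- *In its favour:* the symmetry of A1 fixes the whole substitution pattern of ring A. A4 has a single free ring carbon, so the later C-acylation has no regiochemical choice. No hot sigmatropic step is needed. On placing the 7-OMe it is the equal of the chosen plan, which also brings that group in with 1.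
- *Against it here:* acyclic enol ethers tend to be O-acylated by A3 and to end as pyranones. The acylation also releases strong acid next to two prenyl groups that flank nascent phenols. After A4 the route still needs an acylation between two hydroxyls, an acyl shift and an acid ring closure with all three prenyl groups present.
- *Comparison:* structurally it builds a ring that 1 already supplies. Mechanistically it leaves the real problem, survival of prenyl, unsolved. In step count it is about equal, since A1 needs a short synthesis of its own.

**Alternative 2:** Ring B is cut at C1'–C2' and C5'–C6'.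
- *Forward key step:* the bis-silyloxyfuran A6, made from A5 by double silylation, adds as a diene to the terminal alkyne of the 2-ethynylchromone A7. The oxygen bridge opens at the silyloxy-bearing bridgehead and the ring aromatises to A8.
- *In its favour:* the 2',4',5' oxygen pattern arrives with predictable orientation, because the more nucleophilic C5 of A6 should bond to the alkyne terminus, the vinylogous acceptor position of the chromone. The step is thermal and metal-free. Ring B appears last and never meets base and air as a free hydroxyquinol. On that point it is better than the chosen plan, where 6 and 13 must be handled under argon.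
- *Against it here:* A7 needs its own multi-step synthesis and must carry three prenyl groups through it. The allyl surrogate cannot be used, since a terminal alkyne would not tolerate alkene metathesis. Silyloxyfurans often react as vinylogous enol ethers by conjugate addition rather than by cycloaddition. A8 still needs acid to free O5 beside the C6 prenyl group.
- *Comparison:* structurally it spends its key step on a ring that 6 supplies intact. Mechanistically it is elegant but less certain. The sequence is expected to be several steps longer.

**Alternative 3:** Ring C is cut at C3–C4 and O1–C2.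
- *Forward key step:* the symmetric aldehyde A9 and the aryl prenyl alkyne A10 are joined under [Cp*RhCl2]2 with Cu(OAc)2. Phenoxide-directed activation of the aldehyde C–H bond gives an acyl rhodacycle of trivalent rhodium. The alkyne inserts with its aryl-bearing carbon next to the metal, C–O reductive elimination closes the pyranone, and divalent copper reoxidises the catalyst. The product is A11.
- *In its favour:* it is the most convergent cut. Ring C and the substituents on C2 and C3 appear in one step. The symmetry of A9 removes the question of which hydroxyl closes. No diketone and no acid cyclodehydration are needed. In convergence and step count it is better than the chosen plan.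
- *Against it here:* three prenyl groups face a hot oxidative step, where ortho-prenyl phenols can cyclise to chromenes. The CH2 of A10, both propargylic and allylic, can isomerise to a conjugated enyne. The aryl group that should steer insertion is twisted by its ortho substituent. A9 is hindered and electron-rich. A11 must finally lose three acetal protecting groups in acid with a 2'-oxygen next to the C3 prenyl group.
- *Comparison:* the plan is shorter but puts its risk into one unproven coupling and an acidic end game. The chosen plan is longer but uses reaction types of known scope and ends with a base-labile protecting group.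

Key step: step 9

**Remarks**
- Compound 1 is taken as a catalogue chemical, so the 7-OMe is present from the start.
- Where one reagent acts two or three times at like sites in one operation, the partly converted species are not counted as separate compounds.
- The structures of 14 and 16 agree with 17 atom for atom and need no correction. The changes made concern only how 14 is reached.

## Route

Step 1
Reactants: 1 2',6'-dihydroxy-4'-methoxyacetophenone; 2 allyl bromide
Product: 3 1-[2,6-bis(allyloxy)-4-methoxyphenyl]ethan-1-one
Conditions: allyl bromide (2.6 equiv), K2CO3 (3 equiv), DMF, 60 °C, argon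
Reagents that add atoms: allyl bromide (2), C=CCBr
Why: Williamson ether synthesis; carbonate in a polar aprotic solvent favours O- over C-alkylation of the phenoxide, and warming overcomes the hydrogen bond that holds the second hydroxyl to the ketone.

Step 2
Reactants: 3 1-[2,6-bis(allyloxy)-4-methoxyphenyl]ethan-1-one; 2 allyl bromide
Product: 4 1-[2,6-bis(allyloxy)-4-methoxyphenyl]pent-4-en-1-one
Conditions: LiN(i-Pr)2 (1.05 equiv), THF, −78 °C; then allyl bromide (1.2 equiv), −78 → −20 °C
Reagents that add atoms: allyl bromide (2), C=CCBr
Why: Alkylation of a kinetic lithium enolate; the methyl ketone is the only acidic site because both phenols are capped, and the reactive allylic halide should be consumed cold before proton exchange can lead to a second alkylation.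

Step 3
Reactants: 4 1-[2,6-bis(allyloxy)-4-methoxyphenyl]pent-4-en-1-one
Product: 5 1-(3,5-diallyl-2,6-dihydroxy-4-methoxyphenyl)pent-4-en-1-one
Conditions: N,N-diethylaniline, 195 °C, argon
Reagents that add atoms: none
Why: Twofold aromatic Claisen rearrangement; each allyloxy group has one free ortho carbon, and even a detour through the acyl-bearing carbon followed by a Cope shift to the para carbon gives the same symmetric product, while the basic solvent keeps the new ortho-allyl phenols from cyclising.

Step 4
Reactants: 6 2,4,5-trihydroxybenzoic acid; 2 allyl bromide
Product: 8 2,4,5-tris(allyloxy)benzoic acid, via allyl 2,4,5-tris(allyloxy)benzoate 7 (not isolated)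
Conditions: allyl bromide (4.6 equiv), K2CO3 (5 equiv), degassed DMF, 60 °C, argon; then NaOH, MeOH/H2O, 50 °C; HCl to pH 2
Reagents that add atoms: allyl bromide (2), C=CCBr
Why: Exhaustive Williamson and carboxylate alkylation followed by saponification of the only ester; aryl allyl ethers are inert to hydroxide, and air is excluded because the hydroxyquinol anion is readily oxidised.

Step 5
Reactants: 8 2,4,5-tris(allyloxy)benzoic acid; 5 1-(3,5-diallyl-2,6-dihydroxy-4-methoxyphenyl)pent-4-en-1-one
Product: 10 4,6-diallyl-3-hydroxy-5-methoxy-2-(pent-4-enoyl)phenyl 2,4,5-tris(allyloxy)benzoate, via 2,4,5-tris(allyloxy)benzoyl chloride 9 (not isolated)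
Conditions: (COCl)2, cat. DMF, CH2Cl2, 0 °C → rt, evaporate; then 5, Et3N, DMAP (cat.), CH2Cl2, 0 °C → rt
Reagents that add atoms: none
Why: Acid chloride formation and DMAP-catalysed O-acylation of a phenol; after the first acylation the remaining hydroxyl is hydrogen-bonded to the ketone and flanked by an allyl group, so one equivalent of 9 should give the monoester.

Step 6
Reactants: 10 4,6-diallyl-3-hydroxy-5-methoxy-2-(pent-4-enoyl)phenyl 2,4,5-tris(allyloxy)benzoate
Product: 11 2-allyl-1-(3,5-diallyl-2,6-dihydroxy-4-methoxyphenyl)-3-[2,4,5-tris(allyloxy)phenyl]propane-1,3-dione (racemic at C2, may equilibrate with its cyclic hemiketal)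
Conditions: LiN(SiMe3)2 (3.3 equiv), THF, −20 °C → rt; AcOH quench
Reagents that add atoms: none
Why: Baker–Venkataraman rearrangement; the ketone enolate attacks the neighbouring aryl ester through a six-membered transition state and the phenoxide leaves, while the non-nucleophilic amide base avoids ester cleavage, retro-Claisen fragmentation and migration of the allyl ether double bonds. The stereocentre at C2 is not controlled and disappears in step 7.

Step 7
Reactants: 11 2-allyl-1-(3,5-diallyl-2,6-dihydroxy-4-methoxyphenyl)-3-[2,4,5-tris(allyloxy)phenyl]propane-1,3-dione
Product: 12 3,6,8-triallyl-5-hydroxy-7-methoxy-2-[2,4,5-tris(allyloxy)phenyl]chromen-4-one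
Conditions: p-TsOH·H2O (10 mol%), toluene, 4 Å molecular sieves, 80 °C
Reagents that add atoms: none
Why: Acid-catalysed cyclodehydration of an ortho-hydroxyaryl 1,3-diketone (6-exo-trig addition of a ring A hydroxyl to the ring B carbonyl, then loss of water); only ring A has free hydroxyls because O2' is still allylated, so closure can go one way only, and a catalytic sulfonic acid at this temperature should not protonate monosubstituted alkenes.

Step 8
Reactants: 12 3,6,8-triallyl-5-hydroxy-7-methoxy-2-[2,4,5-tris(allyloxy)phenyl]chromen-4-one
Product: 14 3,6,8-triallyl-5-hydroxy-7-methoxy-2-(2,4,5-triacetoxyphenyl)chromen-4-one, via 3,6,8-triallyl-5-hydroxy-7-methoxy-2-(2,4,5-trihydroxyphenyl)chromen-4-one 13 (not isolated)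
Conditions: Pd(PPh3)4 (5 mol%), morpholine (6 equiv), degassed THF, rt, argon; evaporate; then Ac2O (12 equiv), pyridine, 0 °C → rt
Reagents that add atoms: acetic anhydride, CC(=O)OC(C)=O
Why: Tsuji–Trost deallylation followed by acetylation; zerovalent palladium ionises only the three O-allyl groups (phenoxide leaving groups) and morpholine traps the allyl cation, while the C-allyl groups have no leaving group. Without DMAP the anhydride should acetylate the three ring B phenols and leave the 5-OH, which is chelated to C4=O and shielded by the C6 allyl group; acetylating in the same flask keeps the oxidation-prone triol 13 away from air.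

Step 9
Reactants: 14 3,6,8-triallyl-5-hydroxy-7-methoxy-2-(2,4,5-triacetoxyphenyl)chromen-4-one; 15 2-methyl-2-butene
Product: 16 5-hydroxy-7-methoxy-3,6,8-tris(3-methylbut-2-enyl)-2-(2,4,5-triacetoxyphenyl)chromen-4-one
Conditions: second-generation Grubbs catalyst RuCl2(=CHPh)(PCy3)(H2IMes) (3 × 2.5 mol%), 2-methyl-2-butene/CH2Cl2 1:1, 1,4-benzoquinone (10 mol%), 40 °C, sealed tube, argon
Reagents that add atoms: 2-methyl-2-butene (15), CC=C(C)C
Why: Threefold olefin cross-metathesis by the Chauvin mechanism: 15 converts the benzylidene initiator into the isopropylidene carbene, which adds to each terminal CH=CH2 of 14 to give a ruthenacyclobutane that opens to ArCH2CH=CMe2 and a methylidene carbene; 15 turns the methylidene back into the isopropylidene carbene with loss of propene. The closest known reaction type is the cross-metathesis of allyl arenes and ortho-allyl phenols with 2-methyl-2-butene to prenyl arenes, including several exchanges on one substrate. No ring is closed and no stereocentre or alkene geometry arises, because the new alkene carbon carries two methyl groups. The selectivity needed is cross- over self-metathesis, secured by using 15 as co-solvent so that the isopropylidene carbene is the resting species, and by the trisubstituted products being too hindered to re-enter the cycle. Ring closure between the chains is not a concern: the C6 and C8 allyl groups are meta across the methoxy carbon and the C3 chain is remote. Benzoquinone intercepts ruthenium hydrides that would move the double bonds into conjugation with the arene. The aryl acetates and the chelated 5-OH are poor ligands for ruthenium, and the tetrasubstituted C2=C3 bond of the chromone is inert. A chain that passes through the 2-butenyl stage by way of the ethylidene carbene is still reactive and should be carried on to prenyl by the excess of 15.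

Step 10
Reactants: 16 5-hydroxy-7-methoxy-3,6,8-tris(3-methylbut-2-enyl)-2-(2,4,5-triacetoxyphenyl)chromen-4-one
Product: 17 5-hydroxy-7-methoxy-3,6,8-tris(3-methylbut-2-enyl)-2-(2,4,5-trihydroxyphenyl)chromen-4-one
Conditions: K2CO3 (0.5 equiv), degassed MeOH, argon, 0 °C → rt; NaH2PO4 buffer (pH 6) work-up
Reagents that add atoms: none
Why: Base-catalysed transesterification (Zemplén-type methanolysis) of three aryl acetates; no acid is present at any point, so the prenyl groups cannot cyclise onto the 5-OH, the 2'-OH or the carbonyl, and the absence of oxygen protects the ring B phenoxides.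

## Compound list

1 | 2',6'-dihydroxy-4'-methoxyacetophenone | CC(=O)c1c(O)cc(OC)cc1O | starting material
2 | allyl bromide | C=CCBr | starting material
3 | 1-[2,6-bis(allyloxy)-4-methoxyphenyl]ethan-1-one | CC(=O)c1c(OCC=C)cc(OC)cc1OCC=C | intermediate
4 | 1-[2,6-bis(allyloxy)-4-methoxyphenyl]pent-4-en-1-one | C=CCCC(=O)c1c(OCC=C)cc(OC)cc1OCC=C | intermediate
5 | 1-(3,5-diallyl-2,6-dihydroxy-4-methoxyphenyl)pent-4-en-1-one | C=CCCC(=O)c1c(O)c(CC=C)c(OC)c(CC=C)c1O | intermediate
6 | 2,4,5-trihydroxybenzoic acid | O=C(O)c1cc(O)c(O)cc1O | starting material
7 | allyl 2,4,5-tris(allyloxy)benzoate | C=CCOC(=O)c1cc(OCC=C)c(OCC=C)cc1OCC=C | intermediate (not isolated)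
8 | 2,4,5-tris(allyloxy)benzoic acid | O=C(O)c1cc(OCC=C)c(OCC=C)cc1OCC=C | intermediate
9 | 2,4,5-tris(allyloxy)benzoyl chloride | O=C(Cl)c1cc(OCC=C)c(OCC=C)cc1OCC=C | intermediate (not isolated)
10 | 4,6-diallyl-3-hydroxy-5-methoxy-2-(pent-4-enoyl)phenyl 2,4,5-tris(allyloxy)benzoate | C=CCCC(=O)c1c(O)c(CC=C)c(OC)c(CC=C)c1OC(=O)c1cc(OCC=C)c(OCC=C)cc1OCC=C | intermediate
11 | 2-allyl-1-(3,5-diallyl-2,6-dihydroxy-4-methoxyphenyl)-3-[2,4,5-tris(allyloxy)phenyl]propane-1,3-dione, racemic | C=CCC(C(=O)c1c(O)c(CC=C)c(OC)c(CC=C)c1O)C(=O)c1cc(OCC=C)c(OCC=C)cc1OCC=C | intermediate
12 | 3,6,8-triallyl-5-hydroxy-7-methoxy-2-[2,4,5-tris(allyloxy)phenyl]chromen-4-one | COc1c(CC=C)c(O)c2c(=O)c(CC=C)c(-c3cc(OCC=C)c(OCC=C)cc3OCC=C)oc2c1CC=C | intermediate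
13 | 3,6,8-triallyl-5-hydroxy-7-methoxy-2-(2,4,5-trihydroxyphenyl)chromen-4-one | COc1c(CC=C)c(O)c2c(=O)c(CC=C)c(-c3cc(O)c(O)cc3O)oc2c1CC=C | intermediate (not isolated)
14 | 3,6,8-triallyl-5-hydroxy-7-methoxy-2-(2,4,5-triacetoxyphenyl)chromen-4-one | COc1c(CC=C)c(O)c2c(=O)c(CC=C)c(-c3cc(OC(C)=O)c(OC(C)=O)cc3OC(C)=O)oc2c1CC=C | intermediate
15 | 2-methyl-2-butene | CC=C(C)C | starting material
16 | 5-hydroxy-7-methoxy-3,6,8-tris(3-methylbut-2-enyl)-2-(2,4,5-triacetoxyphenyl)chromen-4-one | COc1c(CC=C(C)C)c(O)c2c(=O)c(CC=C(C)C)c(-c3cc(OC(C)=O)c(OC(C)=O)cc3OC(C)=O)oc2c1CC=C(C)C | intermediate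
17 | 5-hydroxy-7-methoxy-3,6,8-tris(3-methylbut-2-enyl)-2-(2,4,5-trihydroxyphenyl)chromen-4-one | COc1c(CC=C(C)C)c(O)c2c(=O)c(CC=C(C)C)c(-c3cc(O)c(O)cc3O)oc2c1CC=C(C)C | target

## Step count and least certain steps

Total: 10 steps. Longest linear sequence: 9 steps (1, 2, 3, 5, 6, 7, 8, 9, 10); step 4 is the side branch.

**Step 9 (key step).** The most likely failures are migration of the terminal double bonds into conjugation with the arene, caused by ruthenium hydrides from catalyst decay, and stalling after one or two exchanges as the catalyst dies on a substrate with three reacting sites. The fallback replaces metathesis by cleavage and olefination and sets out from 14. Lemieux–Johnson cleavage (K2OsO4·2H2O cat., NaIO4, 2,6-lutidine, dioxane/water) should turn the three terminal alkenes into 5-hydroxy-7-methoxy-3,6,8-tris(2-oxoethyl)-2-(2,4,5-triacetoxyphenyl)chromen-4-one F1. A Wittig reaction with excess isopropylidenetriphenylphosphorane (from isopropyltriphenylphosphonium iodide and KN(SiMe3)2, THF, −78 → 0 °C) should then build the three CH=CMe2 ends and return to the route at 16. Any acetate lost to the basic ylide is of no consequence, since step 10 removes all of them.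

**Step 2.** The risk is over-alkylation through proton transfer between the product ketone and unreacted enolate. The fallback sets out from 3 and postpones the third allyl group. Claisen rearrangement as in step 3 should give 1-(3,5-diallyl-2,6-dihydroxy-4-methoxyphenyl)ethan-1-one F2. Acylation with 9 as in step 5 should give 2-acetyl-4,6-diallyl-3-hydroxy-5-methoxyphenyl 2,4,5-tris(allyloxy)benzoate F3. The acyl shift as in step 6 should give 1-(3,5-diallyl-2,6-dihydroxy-4-methoxyphenyl)-3-[2,4,5-tris(allyloxy)phenyl]propane-1,3-dione F4. C-Allylation of the doubly stabilised central carbon (2, 1.05 equiv; K2CO3, acetone, rt) returns to the route at 11.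

**Step 6.** The risk is a slow acyl shift, because the enolate carbon is secondary and the ester carbonyl is deactivated by three alkoxy groups, so cleavage of the aryl ester may compete. The fallback changes from intramolecular transfer to direct C-acylation. It sets out from 5, which is converted into its trilithium salt (LiN(SiMe3)2, 4 equiv, THF, −78 °C) and treated with the far more electrophilic 9. It returns at 11 and makes no new compound.

**Step 10.** The risk is oxidation of the ring B phenoxides to a hydroxyquinone by traces of air while the acetates are cleaved in basic methanol. The fallback replaces the base-labile group by a fluoride-labile one and sets out from 13, generated as in the first stage of step 8. Silylation (tert-butyldimethylsilyl chloride, imidazole, DMF) should give 3,6,8-triallyl-2-[2,4,5-tris(tert-butyldimethylsilyloxy)phenyl]-5-hydroxy-7-methoxychromen-4-one F5. Metathesis as in step 9 should give 2-[2,4,5-tris(tert-butyldimethylsilyloxy)phenyl]-5-hydroxy-7-methoxy-3,6,8-tris(3-methylbut-2-enyl)chromen-4-one F6. Cleavage of the aryl silyl ethers with KHF2 in methanol at rt, near neutrality, returns to the route at 17.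

## Further compounds

F1 | step 9 | 5-hydroxy-7-methoxy-3,6,8-tris(2-oxoethyl)-2-(2,4,5-triacetoxyphenyl)chromen-4-one | COc1c(CC=O)c(O)c2c(=O)c(CC=O)c(-c3cc(OC(C)=O)c(OC(C)=O)cc3OC(C)=O)oc2c1CC=O
F2 | step 2 | 1-(3,5-diallyl-2,6-dihydroxy-4-methoxyphenyl)ethan-1-one | CC(=O)c1c(O)c(CC=C)c(OC)c(CC=C)c1O
F3 | step 2 | 2-acetyl-4,6-diallyl-3-hydroxy-5-methoxyphenyl 2,4,5-tris(allyloxy)benzoate | CC(=O)c1c(O)c(CC=C)c(OC)c(CC=C)c1OC(=O)c1cc(OCC=C)c(OCC=C)cc1OCC=C
F4 | step 2 | 1-(3,5-diallyl-2,6-dihydroxy-4-methoxyphenyl)-3-[2,4,5-tris(allyloxy)phenyl]propane-1,3-dione | C=CCc1c(O)c(C(=O)CC(=O)c2cc(OCC=C)c(OCC=C)cc2OCC=C)c(O)c(CC=C)c1OC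
F0 | step 6 | none | none
F5 | step 10 | 3,6,8-triallyl-2-[2,4,5-tris(tert-butyldimethylsilyloxy)phenyl]-5-hydroxy-7-methoxychromen-4-one | COc1c(CC=C)c(O)c2c(=O)c(CC=C)c(-c3cc(O[Si](C)(C)C(C)(C)C)c(O[Si](C)(C)C(C)(C)C)cc3O[Si](C)(C)C(C)(C)C)oc2c1CC=C
F6 | step 10 | 2-[2,4,5-tris(tert-butyldimethylsilyloxy)phenyl]-5-hydroxy-7-methoxy-3,6,8-tris(3-methylbut-2-enyl)chromen-4-one | COc1c(CC=C(C)C)c(O)c2c(=O)c(CC=C(C)C)c(-c3cc(O[Si](C)(C)C(C)(C)C)c(O[Si](C)(C)C(C)(C)C)cc3O[Si](C)(C)C(C)(C)C)oc2c1CC=C(C)C
A1 | alternative 1 | 2,10-dimethylundeca-2,9-dien-6-one | CC(C)=CCCC(=O)CCC=C(C)C
A2 | alternative 1 | 6-methoxy-2,10-dimethylundeca-2,5,9-triene (methyl enol ether of A1, geometry at C5 not defined) | COC(=CCC=C(C)C)CCC=C(C)C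
A3 | alternative 1 | malonyl dichloride | O=C(Cl)CC(=O)Cl
A4 | alternative 1 | 5-methoxy-4,6-bis(3-methylbut-2-enyl)benzene-1,3-diol | COc1c(CC=C(C)C)c(O)cc(O)c1CC=C(C)C
A5 | alternative 2 | tetronic acid | O=C1C=C(O)CO1
A6 | alternative 2 | 2,4-bis(tert-butyldimethylsilyloxy)furan | CC(C)(C)[Si](C)(C)Oc1cc(O[Si](C)(C)C(C)(C)C)co1
A7 | alternative 2 | 2-ethynyl-7-methoxy-5-(methoxymethoxy)-3,6,8-tris(3-methylbut-2-enyl)chromen-4-one | COCOc1c(CC=C(C)C)c(OC)c(CC=C(C)C)c2oc(C#C)c(CC=C(C)C)c(=O)c12
A8 | alternative 2 | 2-[2,4-bis(tert-butyldimethylsilyloxy)-5-hydroxyphenyl]-7-methoxy-5-(methoxymethoxy)-3,6,8-tris(3-methylbut-2-enyl)chromen-4-one | COc1c(CC=C(C)C)c(OCOC)c2c(=O)c(CC=C(C)C)c(-c3cc(O)c(O[Si](C)(C)C(C)(C)C)cc3O[Si](C)(C)C(C)(C)C)oc2c1CC=C(C)C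
A9 | alternative 3 | 2,6-dihydroxy-4-methoxy-3,5-bis(3-methylbut-2-enyl)benzaldehyde | COc1c(CC=C(C)C)c(O)c(C=O)c(O)c1CC=C(C)C
A10 | alternative 3 | 1,2,4-tris(methoxymethoxy)-5-(5-methylhex-4-en-1-ynyl)benzene | COCOc1cc(OCOC)c(C#CCC=C(C)C)cc1OCOC
A11 | alternative 3 | 5-hydroxy-7-methoxy-3,6,8-tris(3-methylbut-2-enyl)-2-[2,4,5-tris(methoxymethoxy)phenyl]chromen-4-one | COc1c(CC=C(C)C)c(O)c2c(=O)c(CC=C(C)C)c(-c3cc(OCOC)c(OCOC)cc3OCOC)oc2c1CC=C(C)C
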